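**Retrosynthetic overview**
1. Numbering: C1(Me)=C2, C3 (ArA, chalcone resorcinol ring), C4 (C7 ketone to ArB, the chromene), C5 (ArC), C6H2; ArD is the chalcone B ring. The plan rests on one feature: C1–C6 plus the methyl carbon are the skeleton of 5-methylcyclohex-2-enone, with C3 as carbonyl, C4=C5 as alkene and C1 as the only stereocentre.
2. Removed first are the seven MOM ethers, the C7 ketone (from its carbinol) and the chalcone arm. The arm is made by Claisen–Schmidt condensation on an ArA acetyl group before C7 is oxidised, so C4 is never alpha to a ketone under base.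
3. C1=C2 and C3–H go back to the C2=C3 aryl alkene by a suprafacial 1,3-hydrogen shift that moves the C1 hydrogen to C3. C3–ArA comes from Suzuki coupling of the kinetic C3 enol triflate.
4. Key disconnection: C5–ArC (conjugate addition) and C4–C7 (aldol) are cut in one operation. This gives (S)-5-methylcyclohex-2-enone, the ArC Grignard reagent and the ArB aldehyde.
5. Rings: the carbocycle comes intact from (R)-pulegone after a 1,3-carbonyl transposition. The pyran ring of ArB is the only ring made (step 9, before the key step), and no ring closes afterwards.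

Key step: step 11

Remark: "upper face" means the face of the C1 methyl group. Centres that are destroyed later (the spiro and sulfur-bearing carbons of 2–4, the carbinol of 7, the C7 carbinol) are carried as formed.

**Step 1**
Reactants: 1 (R)-pulegone
Product: 2 pulegone oxide, (6R)-2,2,6-trimethyl-1-oxaspiro[2.5]octan-4-one (both spiro epimers)
Conditions: 30% H2O2, NaOH (cat.), MeOH, 0 °C → rt
Reagents that add atoms: hydrogen peroxide, OO
Why: Weitz–Scheffer nucleophilic epoxidation of the enone; the spiro centre needs no control because it becomes sp2 again in step 3.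

**Step 2**
Reactants: 2 pulegone oxide
Product: 3 (5R)-5-methyl-2-(phenylsulfanyl)cyclohexan-1-one (C2 epimers)
Conditions: PhSNa, THF, reflux; aqueous work-up
Reagents that add atoms: sodium benzenethiolate, [Na+].[S-]c1ccccc1
Why: The thiolate opens the oxirane at the carbonyl-activated alpha carbon and the resulting tertiary alkoxide undergoes retro-aldol loss of acetone, which marks with sulfur the alpha carbon remote from the methyl centre.

**Step 3**
Reactants: 3 (5R)-5-methyl-2-(phenylsulfanyl)cyclohexan-1-one
Product: 5 (R)-5-methylcyclohex-2-en-1-one, via α-sulfinyl ketone 4 (not isolated)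
Conditions: mCPBA, CH2Cl2, −78 °C; then CaCO3, toluene, 110 °C
Reagents that add atoms: none
Why: Sulfide oxidation and thermal syn elimination of the sulfoxide, which can only take a hydrogen from C3, so the alkene forms regiospecifically on the side away from the untouched methyl centre.

**Step 4**
Reactants: 5 (R)-5-methylcyclohex-2-en-1-one
Product: 6 trans-epoxy ketone, 4-methyl-7-oxabicyclo[4.1.0]heptan-2-one with the oxirane oxygen anti to the methyl group
Conditions: 30% H2O2, NaOH (cat.), MeOH, 0 °C
Reagents that add atoms: hydrogen peroxide, OO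
Why: Weitz–Scheffer epoxidation in which hydroperoxide adds axially to the beta carbon anti to the methyl group; a minor epimer would converge on the same enone in step 6.

**Step 5**
Reactants: 6 trans-epoxy ketone
Product: 7 (1R,5S)-5-methylcyclohex-2-en-1-ol (OH trans to methyl)
Conditions: N2H4·H2O, AcOH (cat.), MeOH, 0 °C → rt
Reagents that add atoms: none
Why: Wharton transposition; the epoxy hydrazone collapses to an alkenyl diazene that loses nitrogen, which leaves the oxygen on the former beta carbon with its C–O configuration retained.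

**Step 6**
Reactants: 7 (1R,5S)-5-methylcyclohex-2-en-1-ol
Product: 8 (S)-5-methylcyclohex-2-en-1-one
Conditions: MnO2, CH2Cl2, rt
Reagents that add atoms: none
Why: Neutral allylic alcohol oxidation completes the 1,3-carbonyl transposition; the methyl centre is unchanged in space, but carbonyl and alkene have changed sides, so the ring is now the (S)-enone.

**Step 7**
Reactants: 9 4-bromoresorcinol
Product: 10 1-bromo-2,4-bis(methoxymethoxy)benzene
Conditions: MOMCl, iPr2NEt, CH2Cl2, 0 °C → rt
Reagents that add atoms: chloromethyl methyl ether, COCCl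
Why: O-alkylation of both phenols gives base- and organometal-stable acetal ethers.

**Step 8**
Reactants: 10 1-bromo-2,4-bis(methoxymethoxy)benzene
Product: 11 2,4-bis(methoxymethoxy)phenylmagnesium bromide (titrated THF solution, used directly)
Conditions: Mg turnings (I2-activated), THF, 40 °C
Reagents that add atoms: magnesium, [Mg]
Why: Grignard formation by direct magnesium insertion into the aryl bromide, helped by the ortho acetal oxygen; MOM ethers are inert to the reagent.

**Step 9**
Reactants: 12 2,4-dihydroxybenzaldehyde; 13 3-methylbut-2-enal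
Product: 14 5-hydroxy-2,2-dimethyl-2H-chromene-6-carbaldehyde
Conditions: ethylenediammonium diacetate (10 mol %), xylene, 140 °C
Reagents that add atoms: none
Why: Knoevenagel-type condensation at C3 of the resorcinol, then oxa-6π electrocyclisation of the ortho-quinone methide; the 2-OH is held by its hydrogen bond to the formyl group, so the 4-OH closes the pyran ring and the angular chromene results.

**Step 10**
Reactants: 14 5-hydroxy-2,2-dimethyl-2H-chromene-6-carbaldehyde
Product: 15 5-(methoxymethoxy)-2,2-dimethyl-2H-chromene-6-carbaldehyde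
Conditions: MOMCl, iPr2NEt, CH2Cl2, 0 → 40 °C
Reagents that add atoms: chloromethyl methyl ether, COCCl
Why: O-alkylation of the chelated phenol removes the only acidic proton, so the aldehyde can meet an enolate.

**Step 11**
Reactants: 8 (S)-5-methylcyclohex-2-en-1-one; 11 2,4-bis(methoxymethoxy)phenylmagnesium bromide; 15 5-(methoxymethoxy)-2,2-dimethyl-2H-chromene-6-carbaldehyde
Product: 17 anti aldol adduct (2S,3S,5S)-3-[2,4-bis(methoxymethoxy)phenyl]-2-{(R)-hydroxy[5-(methoxymethoxy)-2,2-dimethyl-2H-chromen-6-yl]methyl}-5-methylcyclohexan-1-one, via magnesium enolate 16 (not isolated)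
Conditions: 11 (1.1 equiv), CuBr·SMe2 (10 mol %), THF, slow addition of 8, −78 → −40 °C; then 15 (1.3 equiv), −78 °C; sat. aq NH4Cl at −78 °C
Reagents that add atoms: none
Why: The Grignard reagent transmetallates to an aryl cuprate that binds the C4=C5 alkene of 8, adds at C5 and reductively eliminates to the regiodefined C3–C4 magnesium enolate 16, which takes up aldehyde 15 through a closed Zimmerman–Traxler transition state. The closest known reaction type is the copper-catalysed conjugate addition of Grignard reagents to cyclic enones with aldol trapping of the enolate (three-component coupling), for which trans addition to 5-substituted cyclohexenones is the rule. No ring is closed; the two new skeletal bonds are C5–ArC and C4–C7. C5 is set by the C1 methyl group, since axial attack on the half-chair with a pseudo-equatorial methyl group places ArC trans to it; C4 is set by ArC, since the aldehyde reaches the enolate on the face away from the new aryl group; C7 follows from the chair transition state of the ring (E)-enolate (anti) and is erased in step 22. The step needs 1,4- over 1,2-addition, secured by copper, low temperature and slow addition of 8, and an enolate that does not migrate to C2, secured by adding 15 at −78 °C with no proton source present. The cold quench protects the aldolate from retro-aldol cleavage and dehydration.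

**Step 12**
Reactants: 17 anti aldol adduct
Product: 18 C7 tert-butyldimethylsilyl ether of 17 (all centres as in 17)
Conditions: TBSOTf, 2,6-lutidine, CH2Cl2, −78 → 0 °C
Reagents that add atoms: tert-butyldimethylsilyl triflate, CC(C)(C)[Si](C)(C)OS(=O)(=O)C(F)(F)F
Why: Silylation of the hindered carbinol under non-nucleophilic, weakly basic conditions blocks retro-aldol cleavage and adds bulk to the upper face; at low temperature the MOM ethers and the ketone should not react.

**Step 13**
Reactants: 18 C7 silyl ether
Product: 20 C3 enol triflate (C2=C3 alkene with OTf on C3; C1, C4, C5 and C7 as in 18), via potassium enolate 19 (not isolated)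
Conditions: KHMDS, THF, −78 °C; then N-(5-chloropyridin-2-yl)triflimide, −78 → 0 °C
Reagents that add atoms: N-(5-chloropyridin-2-yl)bis(trifluoromethanesulfonimide), O=S(=O)(N(c1ccc(Cl)cn1)S(=O)(=O)C(F)(F)F)C(F)(F)F
Why: Kinetic deprotonation takes the accessible C2 methylene proton rather than the shielded tertiary C4–H (whose loss would also expel silanolate), and O-triflation fixes that regiochemistry without touching a stereocentre.

**Step 14**
Reactants: 21 2,4-dihydroxyacetophenone
Product: 22 1-(2,4-dihydroxy-3-iodophenyl)ethan-1-one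
Conditions: I2, HIO3, EtOH/H2O, rt
Reagents that add atoms: iodine, II; iodic acid, O=I(=O)O
Why: Electrophilic aromatic iodination at the position between the two hydroxyl groups, the most activated site of the chelated resacetophenone nucleus under iodine/iodic acid conditions.

**Step 15**
Reactants: 22 1-(2,4-dihydroxy-3-iodophenyl)ethan-1-one
Product: 23 1-[3-iodo-2,4-bis(methoxymethoxy)phenyl]ethan-1-one
Conditions: MOMCl, iPr2NEt, DMF, 0 → 50 °C
Reagents that add atoms: chloromethyl methyl ether, COCCl
Why: O-alkylation of both phenols with an amine base too weak to enolise the methyl ketone.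

**Step 16**
Reactants: 23 1-[3-iodo-2,4-bis(methoxymethoxy)phenyl]ethan-1-one
Product: 24 1-[2,4-bis(methoxymethoxy)-3-(4,4,5,5-tetramethyl-1,3,2-dioxaborolan-2-yl)phenyl]ethan-1-one
Conditions: PdCl2(MeCN)2 (3 mol %), SPhos, pinacolborane, Et3N, dioxane, 80 °C
Reagents that add atoms: pinacolborane, CC1(C)OBOC1(C)C
Why: Palladium-catalysed borylation of an aryl iodide with pinacolborane; the bulky biaryl phosphine accepts di-ortho-substituted halides and the conditions tolerate the ketone.

**Step 17**
Reactants: 20 C3 enol triflate; 24 ArA pinacol boronate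
Product: 25 C3-aryl alkene (20 with OTf replaced by 3-acetyl-2,6-bis(methoxymethoxy)phenyl; C2=C3 alkene; C1–H on the ArC face)
Conditions: Pd(OAc)2 (5 mol %), SPhos (10 mol %), K3PO4, toluene/H2O 10:1, 60 °C
Reagents that add atoms: none
Why: Suzuki–Miyaura coupling of an alkenyl triflate with a hindered aryl boronate, where the electron-rich bulky ligand speeds transmetallation ahead of protodeboronation; no stereocentre is involved and rotamers about C3–ArA are of no consequence.

**Step 18**
Reactants: 25 C3-aryl alkene
Product: 26 C1=C2 isomer (C3–H on the ArC face; ArA cis to the C4 side chain; C4/C5 trans)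
Conditions: [Ir(cod)(PCy3)(py)]BArF (10 mol %), H2 (1 atm, 2 min) then Ar purge, THF, 25 → 50 °C
Reagents that add atoms: none
Why: Proposed new method: the cationic iridium hydride should bind the C2=C3 alkene on the lower face, anti to the C1 methyl group and the silylated C4 side chain, and insert with H to C3 and Ir to the secondary C2; syn beta-hydride elimination can then only take the cis C1–H, so the hydrogen at C3 ends on the face that C1–H occupied and ArA ends cis to C7, whereas binding on the upper face finds no syn hydrogen at C1 or C4 and can only revert; the di-ortho-substituted ArA is twisted out of conjugation, so the shift exchanges one trisubstituted alkene for another, and it should be driven by release of A(1,2) strain between ArA and the C4 side chain; the closest known reaction type is iridium- or palladium-hydride isomerisation (chain walking) of tri- and tetrasubstituted allylic and alkenyl alcohols, in which the metal stays on one face.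

**Step 19**
Reactants: 12 2,4-dihydroxybenzaldehyde
Product: 27 2,4-bis(methoxymethoxy)benzaldehyde
Conditions: MOMCl, iPr2NEt, CH2Cl2, 0 → 40 °C
Reagents that add atoms: chloromethyl methyl ether, COCCl
Why: O-alkylation of both phenols gives the non-enolisable aldehyde partner for the chalcone.

**Step 20**
Reactants: 26 C1=C2 isomer; 27 2,4-bis(methoxymethoxy)benzaldehyde
Product: 28 (E)-chalcone (26 with the acetyl group extended to C(=O)–CH=CH–ArD; C7 still silylated)
Conditions: KOH, EtOH/THF, rt
Reagents that add atoms: none
Why: Claisen–Schmidt condensation of the only enolisable ketone, with E1cB dehydration giving the (E)-enone; because C7 is still a silyl ether, no ring stereocentre is alpha to a carbonyl group under base.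

**Step 21**
Reactants: 28 (E)-chalcone silyl ether
Product: 29 C7 carbinol (28 with OH in place of OTBS)
Conditions: TBAF, THF, 0 → 40 °C
Reagents that add atoms: none
Why: Fluoride-driven cleavage of the Si–O bond; MOM ethers, chalcone and chromene are inert, and the carbinol is no longer beta to a ketone, so it cannot fragment.

**Step 22**
Reactants: 29 C7 carbinol
Product: 30 hepta-MOM ether of the target (C7 ketone)
Conditions: Dess–Martin periodinane, CH2Cl2, 0 °C → rt
Reagents that add atoms: none
Why: Dess–Martin oxidation of the benzylic secondary alcohol under near-neutral conditions erases the C7 centre without enolising toward C4.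

**Step 23**
Reactants: 30 hepta-MOM ether
Product: 31 CNP0115975.1, (E)-3-(2,4-dihydroxyphenyl)-1-{3-[(1S,5S,6R)-5-(2,4-dihydroxyphenyl)-6-(5-hydroxy-2,2-dimethyl-2H-chromene-6-carbonyl)-3-methylcyclohex-2-en-1-yl]-2,4-dihydroxyphenyl}prop-2-en-1-one
Conditions: 1.25 M HCl in MeOH, THF, 35 °C, dark, Ar
Reagents that add atoms: none
Why: Acid-catalysed transacetalisation of all seven aryl MOM ethers to methanol, a standard release of polyhydroxychalcones, run mild and in the dark to spare the chalcone, the chromene and the C4 centre.

**Compound list**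
1 | (R)-pulegone | C[C@@H]1CCC(=C(C)C)C(=O)C1 | starting material
2 | pulegone oxide (spiro epimers) | C[C@@H]1CCC2(OC2(C)C)C(=O)C1 | intermediate
3 | (5R)-5-methyl-2-(phenylsulfanyl)cyclohexan-1-one (C2 epimers) | C[C@@H]1CCC(Sc2ccccc2)C(=O)C1 | intermediate
4 | (5R)-5-methyl-2-(phenylsulfinyl)cyclohexan-1-one (not isolated) | C[C@@H]1CCC(S(=O)c2ccccc2)C(=O)C1 | intermediate
5 | (R)-5-methylcyclohex-2-en-1-one | C[C@@H]1CC=CC(=O)C1 | intermediate
6 | 4-methyl-7-oxabicyclo[4.1.0]heptan-2-one, oxirane anti to methyl | C[C@@H]1C[C@H]2O[C@H]2C(=O)C1 | intermediate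
7 | (1R,5S)-5-methylcyclohex-2-en-1-ol | C[C@@H]1C[C@@H](O)C=CC1 | intermediate
8 | (S)-5-methylcyclohex-2-en-1-one | C[C@@H]1CC(=O)C=CC1 | intermediate
9 | 4-bromoresorcinol | Oc1ccc(Br)c(O)c1 | starting material
10 | 1-bromo-2,4-bis(methoxymethoxy)benzene | COCOc1ccc(Br)c(OCOC)c1 | intermediate
11 | 2,4-bis(methoxymethoxy)phenylmagnesium bromide | COCOc1ccc([Mg]Br)c(OCOC)c1 | intermediate
12 | 2,4-dihydroxybenzaldehyde | O=Cc1ccc(O)cc1O | starting material
13 | 3-methylbut-2-enal | CC(C)=CC=O | starting material
14 | 5-hydroxy-2,2-dimethyl-2H-chromene-6-carbaldehyde | O=Cc1ccc2c(c1O)C=CC(C)(C)O2 | intermediate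
15 | 5-(methoxymethoxy)-2,2-dimethyl-2H-chromene-6-carbaldehyde | O=Cc1ccc2c(c1OCOC)C=CC(C)(C)O2 | intermediate
16 | C3–C4 magnesium enolate after conjugate addition (not isolated) | C[C@@H]1CC(O[Mg]Br)=C[C@@H](c2ccc(OCOC)cc2OCOC)C1 | intermediate
17 | anti aldol adduct, 4,5-trans and 5,1-trans | C[C@@H]1CC(=O)[C@H]([C@@H](O)c2ccc3c(c2OCOC)C=CC(C)(C)O3)[C@@H](c2ccc(OCOC)cc2OCOC)C1 | intermediate
18 | C7 TBS ether of 17 | C[C@@H]1CC(=O)[C@H]([C@@H](O[Si](C)(C)C(C)(C)C)c2ccc3c(c2OCOC)C=CC(C)(C)O3)[C@@H](c2ccc(OCOC)cc2OCOC)C1 | intermediate
19 | potassium C2=C3 enolate of 18 (not isolated) | C[C@@H]1C=C([O-])[C@H]([C@@H](O[Si](C)(C)C(C)(C)C)c2ccc3c(c2OCOC)C=CC(C)(C)O3)[C@@H](c2ccc(OCOC)cc2OCOC)C1.[K+] | intermediate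
20 | C3 enol triflate | C[C@@H]1C=C(OS(=O)(=O)C(F)(F)F)[C@H]([C@@H](O[Si](C)(C)C(C)(C)C)c2ccc3c(c2OCOC)C=CC(C)(C)O3)[C@@H](c2ccc(OCOC)cc2OCOC)C1 | intermediate
21 | 2,4-dihydroxyacetophenone | CC(=O)c1ccc(O)cc1O | starting material
22 | 1-(2,4-dihydroxy-3-iodophenyl)ethan-1-one | CC(=O)c1ccc(O)c(I)c1O | intermediate
23 | 1-[3-iodo-2,4-bis(methoxymethoxy)phenyl]ethan-1-one | CC(=O)c1ccc(OCOC)c(I)c1OCOC | intermediate
24 | ArA pinacol boronate | CC(=O)c1ccc(OCOC)c(B2OC(C)(C)C(C)(C)O2)c1OCOC | intermediate
25 | C3-aryl C2=C3 alkene | C[C@@H]1C=C(c2c(OCOC)ccc(C(C)=O)c2OCOC)[C@H]([C@@H](O[Si](C)(C)C(C)(C)C)c2ccc3c(c2OCOC)C=CC(C)(C)O3)[C@@H](c2ccc(OCOC)cc2OCOC)C1 | intermediate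
26 | C1=C2 isomer, 3,4-cis and 4,5-trans | CC1=C[C@H](c2c(OCOC)ccc(C(C)=O)c2OCOC)[C@H]([C@@H](O[Si](C)(C)C(C)(C)C)c2ccc3c(c2OCOC)C=CC(C)(C)O3)[C@@H](c2ccc(OCOC)cc2OCOC)C1 | intermediate
27 | 2,4-bis(methoxymethoxy)benzaldehyde | COCOc1ccc(C=O)c(OCOC)c1 | intermediate
28 | (E)-chalcone, C7 TBS ether | CC1=C[C@H](c2c(OCOC)ccc(C(=O)/C=C/c3ccc(OCOC)cc3OCOC)c2OCOC)[C@H]([C@@H](O[Si](C)(C)C(C)(C)C)c2ccc3c(c2OCOC)C=CC(C)(C)O3)[C@@H](c2ccc(OCOC)cc2OCOC)C1 | intermediate
29 | (E)-chalcone, C7 carbinol | CC1=C[C@H](c2c(OCOC)ccc(C(=O)/C=C/c3ccc(OCOC)cc3OCOC)c2OCOC)[C@H]([C@@H](O)c2ccc3c(c2OCOC)C=CC(C)(C)O3)[C@@H](c2ccc(OCOC)cc2OCOC)C1 | intermediate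
30 | hepta-MOM ether of the target | CC1=C[C@H](c2c(OCOC)ccc(C(=O)/C=C/c3ccc(OCOC)cc3OCOC)c2OCOC)[C@H](C(=O)c2ccc3c(c2OCOC)C=CC(C)(C)O3)[C@@H](c2ccc(OCOC)cc2OCOC)C1 | intermediate
31 | CNP0115975.1 | CC1=C[C@H](c2c(O)ccc(C(=O)/C=C/c3ccc(O)cc3O)c2O)[C@H](C(=O)c2ccc3c(c2O)C=CC(C)(C)O3)[C@@H](c2ccc(O)cc2O)C1 | target

**Total step count:** 23.
**Longest linear sequence:** 15 steps (steps 1–6, 11–13, 17, 18, 20–23; from 1 to 31).

**Steps most likely to fail**

1. **Step 18 (1,3-hydrogen shift).**
   - What may go wrong: the catalyst may fail to bind the crowded trisubstituted alkene. The equilibrium may stay on the side of the aryl alkene. The hydride may walk the wrong way on the lower face, to C3=C4 and on toward the silyl ether carbon.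
   - Fallback: it sets out from 18, uses 24, returns at 26, and leaves out steps 13 and 17.
   - The kinetic enolate 19 would be silylated with TMSCl to the trimethylsilyl enol ether F1.
   - Saegusa–Ito oxidation (Pd(OAc)2, MeCN) would give the C1=C2–C3 enone F2.
   - Luche reduction (NaBH4, CeCl3, MeOH, −78 °C) should follow the axial trajectory. It should give the pseudo-equatorial allylic alcohol F3, with the hydroxyl group trans to the C4 side chain.
   - Methyl chloroformate and pyridine would give the allylic methyl carbonate F4.
   - A palladium-catalysed allyl–aryl Suzuki coupling of F4 with 24 (Pd(PPh3)4, THF, 50 °C) ionises anti to the carbonate and passes the aryl group from palladium to carbon. The result is net inversion at the less substituted allyl terminus C3, which places ArA cis to the side chain and gives 26.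

2. **Step 11 (three-component coupling).**
   - What may go wrong: 1,2-addition of the aryl Grignard reagent may compete. The aldol addition to the electron-rich, ortho-substituted aldehyde may be slow or reversible, which would allow enolate equilibration, retro-aldol cleavage or dehydration.
   - Fallback: it sets out from 8 and 11 and returns at 17, with the two bond formations separated.
   - With TMSCl present (CuBr·SMe2 cat., THF, −78 °C) the conjugate addition is accelerated and the enolate is captured as the trimethylsilyl enol ether F5, which can be purified.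
   - A Mukaiyama aldol addition of F5 to 15 (BF3·OEt2, CH2Cl2, −78 °C, aqueous work-up) proceeds through an open transition state and is not reversible under the conditions. It still attacks the face away from ArC, giving 17 (the C7 configuration is immaterial).

3. **Step 23 (global deprotection).**
   - What may go wrong: before the last MOM ethers leave, acid may induce ring closures. These include ketal formation between the C7 carbonyl group and the ortho phenols of ArA and ArC, closure of the chalcone to flavanone or flavylium forms, and addition of a phenol to C1=C2 or to the chromene alkene. Acid may also enolise toward C4.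
   - Fallback: it sets out from 30 and returns at 31, replacing Brønsted acid solvolysis by a protecting-group exchange.
   - TESOTf and 2,2'-bipyridyl (MeCN, 0 °C → rt) convert aryl MOM ethers directly into aryl silyl ethers, giving the heptakis(triethylsilyl) ether F6.
   - Buffered fluoride (Et3N·3HF, THF, 0 °C) then frees the seven phenols at near-neutral pH.

**Further compounds**
F1 | step 18 | trimethylsilyl enol ether of 18 (C2=C3) | C[C@@H]1C=C(O[Si](C)(C)C)[C@H]([C@@H](O[Si](C)(C)C(C)(C)C)c2ccc3c(c2OCOC)C=CC(C)(C)O3)[C@@H](c2ccc(OCOC)cc2OCOC)C1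
F2 | step 18 | C1=C2–C3 enone | CC1=CC(=O)[C@H]([C@@H](O[Si](C)(C)C(C)(C)C)c2ccc3c(c2OCOC)C=CC(C)(C)O3)[C@@H](c2ccc(OCOC)cc2OCOC)C1
F3 | step 18 | C3 allylic alcohol, OH trans to the C4 side chain | CC1=C[C@@H](O)[C@H]([C@@H](O[Si](C)(C)C(C)(C)C)c2ccc3c(c2OCOC)C=CC(C)(C)O3)[C@@H](c2ccc(OCOC)cc2OCOC)C1
F4 | step 18 | C3 allylic methyl carbonate | CC1=C[C@@H](OC(=O)OC)[C@H]([C@@H](O[Si](C)(C)C(C)(C)C)c2ccc3c(c2OCOC)C=CC(C)(C)O3)[C@@H](c2ccc(OCOC)cc2OCOC)C1
F5 | step 11 | trimethylsilyl enol ether of the conjugate adduct (C3=C4) | C[C@@H]1CC(O[Si](C)(C)C)=C[C@@H](c2ccc(OCOC)cc2OCOC)C1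
F6 | step 23 | heptakis(triethylsilyl) ether of the target | CC1=C[C@H](c2c(O[Si](CC)(CC)CC)ccc(C(=O)/C=C/c3ccc(O[Si](CC)(CC)CC)cc3O[Si](CC)(CC)CC)c2O[Si](CC)(CC)CC)[C@H](C(=O)c2ccc3c(c2O[Si](CC)(CC)CC)C=CC(C)(C)O3)[C@@H](c2ccc(O[Si](CC)(CC)CC)cc2O[Si](CC)(CC)CC)C1
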